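The earlier runs and the new flask come from a simulation from invented constants; scatter was added.

Percent of the electrophile charged was my unit, and on that scale the nucleophile charge reads as a ceiling. If each product takes up one nucleophile, conversion stops at the ceiling, nucleophile charged over electrophile charged, 90.0 %, with the nucleophile as limiting reagent. Grey and green have the same electrophile and nucleophile charges, so they share this ceiling.

all flasks: electrophile 0.13 M; nucleophile 0.117 M

| charge | free base | remark | time |
|---|---|---|---|
| maple | 0.27 M | run made earlier |  |
| oak | 0.30 M | run made earlier |  |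
| birch | 0.28 M | run made earlier |  |
| grey | 0.390 M |  | 5.0 min |
| green | 0.260 M |  | 5.0 min |

| run | time / min | electrophile / % | product / % |
|---|---|---|---|
| maple | 0.200 | 68.3 | 31.4 |
| maple | 0.417 | 55.9 | 43.2 |
| maple | 0.667 | 49.0 | 51.0 |
| maple | 1.33 | 39.7 | 59.0 |
| maple | 2.50 | 30.7 | 68.4 |
| oak | 0.500 | 53.7 | 47.3 |
| oak | 1.00 | 43.3 | 55.6 |
| oak | 1.50 | 39.1 | 61.9 |
| oak | 2.00 | 34.8 | 66.0 |
| oak | 2.50 | 30.6 | 69.4 |
| birch | 0.200 | 68.8 | 31.7 |
| birch | 0.667 | 48.9 | 51.2 |
| birch | 1.33 | 40.5 | 60.3 |
| birch | 2.00 | 34.5 | 65.4 |
| birch | 2.50 | 31.3 | 68.6 |

(each reading ± 0.5 percentage points)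

- the numbers in the tables scatter by 0.5 percentage points (one standard deviation)

* part of the electrophile that has reacted at the end, grey
* part of the electrophile that has reacted at the end, green
* what raising the concentration of free base from its lowest to its highest value here does to the part of the electrophile that has reacted (changes below 5 percentage points count as none) (it falls / no change / it rises)

My decision was whether the next flask needed grey's 0.390 M of free base or could stand on green's 0.260 M. At 2.50 min, the electrophile left read 30.7 %, 31.3 % and 30.6 % at 0.27 M, 0.28 M and 0.30 M of free base, which shows no trend against a scatter of 0.5 percentage points. Both new charges lie outside that range, so this was a judgement, but I chose green.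

For the end I joined the readings to the ceiling. In the maple run, time grew to twice its value from 1.33 min to 2.50 min, and product rose 9.4 points. One more such step from 68.4 % gave me 77.8 % at 5.0 min, still below the ceiling.

The forecast said 77 % for grey and 77 % for green, under my 77.8 %, and no change, on the grounds that “The three runs overlay within scatter”.

Grey gave 77.8 % and green 77.8 %, a change of 0 points, so the answer on free base was no change.

    electrophile + nucleophile → acid set free + product (k = 0.390 M⁻¹ s⁻¹)
    nucleophile + acid set free ⇌ protonated nucleophile, settled at all times (K = 140 M⁻¹)
    acid set free + free base ⇌ salt of the base, settled at all times (K = 3.20 × 10⁵ M⁻¹)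
    electrophile + acid set free ⇌ idle adduct, settled at all times (K = 4.60 M⁻¹)
    nucleophile ⇌ dormant form (K = 1.80, k = 0.0260 s⁻¹)

At 5.00 min grey held 74 % of its free base and green 61 %, with 22 % and 22 % of electrophile left. At 50.0 min grey had reached 89.9 %, against the ceiling of 90.0 %. With 0.52 M of electrophile in a neighbouring flask, the ceiling falls to 22.5 %, and that flask reacted 22.4 % by 5.00 min, with 0.028 % of its nucleophile left.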